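The outer rings (G, I, J) are phloroglucinols whose C2 is bonded to C5 of a crowded 1-aryloxy-2,4,6-trioxygenated ring (F, H, D). As its triketo tautomer, such a ring opens, between the aryl-bearing carbon and a neighbouring carbonyl, to a linear 6-aryl-3,5-dioxohexanoic ester. The hindered biaryl bond is therefore never made by coupling. It is bought as the benzylic C–C bond of an arylacetic acid, and one Claisen closure (benzylic C6 onto ester C1) creates the whole outer ring. The precursor is this keto ester with C3 masked as methyl enol ether, which excludes the inert hydroxypyrone anion. The resulting phenol serves three times in SNAr/Baeyer–Villiger sequences.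

Key step: step 6

Ring letters:
- A is the terminal 3,5-dihydroxyphenoxy ring.
- B is the core ring with O–A on its central oxygenated carbon, O–C and O–D on the two flanking carbons, and OH para to O–A.
- C is the 2,6-dihydroxy-1,4-phenylenedioxy ring between B and E.
- E is the second core ring, with O–C central, O–F and O–H flanking, and OH para.
- D, F, H are the inner biaryl rings, and J, G, I are the outer rings on D, F, H.

Abbreviation: HMB = 2,2',4,4',6,6'-hexamethoxybiphenyl-3-yl.

Remark on stereochemistry: the target has no stereocentre and no stereogenic axis, because each outer ring is symmetric about its biaryl bond.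

Assumption: 2,4,6-trimethoxyphenylacetic acid (1) is taken as a catalogue compound.

Step 1
Reactants: 1 2,4,6-trimethoxyphenylacetic acid
Product: 3 N-methoxy-N-methyl-2-(2,4,6-trimethoxyphenyl)acetamide, via acyl imidazolide 2 (not isolated)
Conditions: 1,1'-carbonyldiimidazole, CH2Cl2, rt; then MeNHOMe·HCl, rt
Reagents that add atoms: N,O-dimethylhydroxylamine hydrochloride, CNOC.Cl
Why: Carbonyldiimidazole activation followed by aminolysis (Weinreb amide formation) is routine for arylacetic acids, and this amide later stops acyl transfer at the ketone stage.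

Step 2
Reactants: 3 N-methoxy-N-methyl-2-(2,4,6-trimethoxyphenyl)acetamide
Product: 5 2-(3-formyl-2,4,6-trimethoxyphenyl)-N-methoxy-N-methylacetamide, via aryl iminium chloride 4 (not isolated)
Conditions: POCl3, DMF, 0 °C to rt; then H2O
Reagents that add atoms: N,N-dimethylformamide, CN(C)C=O; water, O
Why: Vilsmeier–Haack formylation: the two free ring positions are equivalent, each is ortho, ortho and para to a methoxy group, and the first formyl group deactivates the ring, so one monoaldehyde should result.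

Step 3
Reactants: 5 2-(3-formyl-2,4,6-trimethoxyphenyl)-N-methoxy-N-methylacetamide
Product: 7 2-(3-hydroxy-2,4,6-trimethoxyphenyl)-N-methoxy-N-methylacetamide, via aryl formate 6 (not isolated)
Conditions: mCPBA, CH2Cl2, 0 °C to rt; aq Na2S2O3/NaHCO3 wash; then MeOH, cat. Et3N, rt
Reagents that add atoms: 3-chloroperoxybenzoic acid, O=C(OO)c1cccc(Cl)c1
Why: Baeyer–Villiger (Dakin-type) oxidation: in the peracid adduct of a 2,4,6-trialkoxybenzaldehyde the electron-rich aryl group migrates rather than hydrogen, and the labile aryl formate is removed by transesterification without touching the amide.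

Step 4
Reactants: 7 2-(3-hydroxy-2,4,6-trimethoxyphenyl)-N-methoxy-N-methylacetamide
Product: 8 2-[3-(benzyloxy)-2,4,6-trimethoxyphenyl]-N-methoxy-N-methylacetamide
Conditions: BnBr, K2CO3, DMF, 50 °C
Reagents that add atoms: benzyl bromide, BrCc1ccccc1
Why: Williamson etherification marks the one oxygen that is to become a diaryl ether bridge with a group that can later be removed in the presence of methyl ethers.

Step 5
Reactants: 8 2-[3-(benzyloxy)-2,4,6-trimethoxyphenyl]-N-methoxy-N-methylacetamide; 9 methyl (2E)-3-methoxybut-2-enoate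
Product: 12 methyl (2E)-6-[3-(benzyloxy)-2,4,6-trimethoxyphenyl]-3-methoxy-5-oxohex-2-enoate, via lithium dienolate 10 (not isolated), via lithium hemiaminal adduct 11 (not isolated)
Conditions: 9 (2.5 equiv), LiN(iPr)2 (2.4 equiv), THF, −78 °C; then 8, −78 to −30 °C; AcOH quench at −78 °C
Reagents that add atoms: none
Why: Vinylogous Claisen acylation: dienolates of β-alkoxycrotonates (the dioxinone dienolates are the best-studied case) are acylated at the γ-carbon, the chelated adduct 11 holds until the acidic quench so that neither a second addition nor enolisation of the product interferes, and the double-bond geometry is not critical because it equilibrates in step 6.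

Step 6
Reactants: 12 methyl (2E)-6-[3-(benzyloxy)-2,4,6-trimethoxyphenyl]-3-methoxy-5-oxohex-2-enoate
Product: 14 2-[3-(benzyloxy)-2,4,6-trimethoxyphenyl]-5-methoxybenzene-1,3-diol, via cyclohexenedione tautomer 13 (not isolated)
Conditions: NaOMe (5 equiv), MeOH, sealed vessel, 140 °C, argon; then aq HCl, 0 °C
Reagents that add atoms: none
Why: Methoxide deprotonates C4 and C6 of 12 reversibly, but only the C6 carbanion (benzylic and α to the C5 ketone) has an electrophile within reach: it adds to the ester carbonyl C1, methoxide leaves, the C1–C6 bond closes 13, and 13 enolises to the arene and is withdrawn from every equilibrium as its phenolate. The closest known reactions are the alkoxide-induced conversion of 4-methoxy-6-methyl-2-pyrone, through its ring-opened 3-methoxy-5-oxohex-2-enoate, into phloroglucinol monomethyl ether, and the alkoxide-induced Claisen cyclisation of 6-aryl-5-oxohexanoates with di-ortho-substituted aryl groups to 2-arylcyclohexane-1,3-diones. The six-membered ring closes in the 6-(enolendo)-exo-trig mode, which is allowed for this ring size. No stereocentre survives, since C2 of 13 is planarised on enolisation and the new ring is symmetric about the biaryl bond. The step needs C-acylation to win over O-acylation by the C5 enolate oxygen, and the C3 enol ether secures this, because the enol lactone formed by O-acylation stays neutral and is reopened by methoxide, whereas a free C3 carbonyl would end as an unreactive hydroxypyrone anion and would also tie up the ester as a β-keto ester enolate. C2 is vinylic and cannot act as a nucleophile, C4 could only form a four-membered ring, and the E and Z isomers of 12 interconvert by addition and loss of methoxide at C3, so all material can reach the one productive closure.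

Step 7
Reactants: 14 2-[3-(benzyloxy)-2,4,6-trimethoxyphenyl]-5-methoxybenzene-1,3-diol
Product: 15 3-(benzyloxy)-2,2',4,4',6,6'-hexamethoxybiphenyl
Conditions: Me2SO4, K2CO3, acetone, reflux
Reagents that add atoms: dimethyl sulfate, COS(=O)(=O)OC
Why: Phenolate O-alkylation with the hard electrophile dimethyl sulfate (Williamson type) is the usual way to cap phloroglucinol-type phenols without C-methylation.

Step 8
Reactants: 15 3-(benzyloxy)-2,2',4,4',6,6'-hexamethoxybiphenyl
Product: 16 2,2',4,4',6,6'-hexamethoxybiphenyl-3-ol (HMB-OH)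
Conditions: H2 (1 atm), Pd/C, EtOAc–MeOH, rt
Reagents that add atoms: none
Why: Catalytic hydrogenolysis cleaves only the benzylic C–O bond, so exactly one phenol, flanked by two methoxy groups, is set free.

Step 9
Reactants: 16 HMB-OH (2.3 equiv); 17 2,6-difluoro-4-methoxybenzaldehyde
Product: 18 4-methoxy-2,6-bis(HMB-oxy)benzaldehyde
Conditions: Cs2CO3, DMSO, 110 °C, argon
Reagents that add atoms: none
Why: Twofold SNAr: each fluoride is ortho to the formyl acceptor that stabilises the Meisenheimer adduct, the 4-methoxy group is meta to both reacting carbons and so does not push electron density onto them, and 2,6-dialkoxyphenolates are competent nucleophiles towards fluorobenzaldehydes.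

Step 10
Reactants: 18 4-methoxy-2,6-bis(HMB-oxy)benzaldehyde
Product: 20 4-methoxy-2,6-bis(HMB-oxy)phenol, via aryl formate 19 (not isolated)
Conditions: mCPBA, CH2Cl2, 0 °C to rt; aq Na2S2O3/NaHCO3 wash; then MeOH–THF, cat. Et3N, rt
Reagents that add atoms: 3-chloroperoxybenzoic acid, O=C(OO)c1cccc(Cl)c1
Why: Baeyer–Villiger oxidation turns the activating formyl group into the central oxygen of ring E, the aryl group with two ortho and one para oxygen donors migrating in preference to hydrogen, and the peracid is destroyed before the formate is cleaved so that the free p-methoxyphenol never meets the oxidant.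

Step 11
Reactants: 16 HMB-OH; 17 2,6-difluoro-4-methoxybenzaldehyde (2 equiv)
Product: 21 2-fluoro-4-methoxy-6-(HMB-oxy)benzaldehyde
Conditions: K2CO3, DMF, 70 °C, argon
Reagents that add atoms: none
Why: SNAr stopped at the first stage: excess 17 and a lower temperature are used, and the aryloxy group that enters donates into the formyl-bearing ring and slows the second displacement.

Step 12
Reactants: 21 2-fluoro-4-methoxy-6-(HMB-oxy)benzaldehyde; 22 4-bromo-2,6-dimethoxyphenol (1.5 equiv)
Product: 23 2-(4-bromo-2,6-dimethoxyphenoxy)-4-methoxy-6-(HMB-oxy)benzaldehyde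
Conditions: Cs2CO3, DMSO, 110 °C, argon
Reagents that add atoms: none
Why: Second SNAr with an inexpensive phenol in excess: fluoride is by far the best leaving group on the ring, so the aryloxy group already present should not be exchanged, and the C–Br bond, which has no acceptor ortho or para to it, stays intact.

Step 13
Reactants: 23 2-(4-bromo-2,6-dimethoxyphenoxy)-4-methoxy-6-(HMB-oxy)benzaldehyde
Product: 25 2-(4-bromo-2,6-dimethoxyphenoxy)-4-methoxy-6-(HMB-oxy)phenol, via aryl formate 24 (not isolated)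
Conditions: mCPBA, CH2Cl2, 0 °C to rt; aq Na2S2O3/NaHCO3 wash; then MeOH–THF, cat. Et3N, rt
Reagents that add atoms: 3-chloroperoxybenzoic acid, O=C(OO)c1cccc(Cl)c1
Why: The same Baeyer–Villiger oxidation and formate methanolysis create the central oxygen of ring B, and the aryl bromide is inert to the peracid.

Step 14
Reactants: 25 2-(4-bromo-2,6-dimethoxyphenoxy)-4-methoxy-6-(HMB-oxy)phenol; 26 (3,5-dimethoxyphenyl)boronic acid (3 equiv)
Product: 27 1-(4-bromo-2,6-dimethoxyphenoxy)-2-(3,5-dimethoxyphenoxy)-5-methoxy-3-(HMB-oxy)benzene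
Conditions: Cu(OAc)2 (2 equiv), pyridine, 4 Å molecular sieves, CH2Cl2, dry air, rt
Reagents that add atoms: none
Why: Chan–Lam coupling: since the central oxygen of ring B stems from the Baeyer–Villiger step, ring A has to enter as the aryl donor, and this room-temperature coupling mediated by divalent copper is known to accept phenols with two ortho substituents and to leave aryl bromides untouched.

Step 15
Reactants: 20 4-methoxy-2,6-bis(HMB-oxy)phenol; 27 1-(4-bromo-2,6-dimethoxyphenoxy)-2-(3,5-dimethoxyphenoxy)-5-methoxy-3-(HMB-oxy)benzene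
Product: 28 tetracosa-O-methyl ether of the target
Conditions: CuI (20 mol %), picolinic acid (40 mol %), K3PO4, DMSO, 100 °C, argon
Reagents that add atoms: none
Why: Ullmann-type diaryl ether synthesis with the CuI/picolinic acid system, which is suited to hindered phenols, and the C–Br carbon of 27 lies between two hydrogens, so the crowding is on the phenolate side only.

Step 16
Reactants: 28 tetracosa-O-methyl ether of the target
Product: 29 CNP0294555.0
Conditions: BBr3 (60 equiv), CH2Cl2, −78 °C to rt; then ice-water; reversed-phase chromatography under argon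
Reagents that add atoms: none
Why: Lewis-acid ether cleavage: bromide attacks only the sp3 methyl carbon of each boron-complexed ArO–CH3 unit, so diaryl ether and biaryl bonds persist, and the reaction type is standard for polymethoxylated biphenyls and diaryl ethers.

Compound list
1 | 2,4,6-trimethoxyphenylacetic acid | COc1cc(OC)c(CC(=O)O)c(OC)c1 | starting material
2 | 1-[(2,4,6-trimethoxyphenyl)acetyl]imidazole | COc1cc(OC)c(CC(=O)n2ccnc2)c(OC)c1 | intermediate
3 | N-methoxy-N-methyl-2-(2,4,6-trimethoxyphenyl)acetamide | COc1cc(OC)c(CC(=O)N(C)OC)c(OC)c1 | intermediate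
4 | dimethyliminium chloride of aldehyde 5 (ArCH=NMe2+ Cl−) | COc1cc(OC)c(CC(=O)N(C)OC)c(OC)c1C=[N+](C)C.[Cl-] | intermediate
5 | 2-(3-formyl-2,4,6-trimethoxyphenyl)-N-methoxy-N-methylacetamide | COc1cc(OC)c(CC(=O)N(C)OC)c(OC)c1C=O | intermediate
6 | 3-{2-[methoxy(methyl)amino]-2-oxoethyl}-2,4,6-trimethoxyphenyl formate | COc1cc(OC)c(CC(=O)N(C)OC)c(OC)c1OC=O | intermediate
7 | 2-(3-hydroxy-2,4,6-trimethoxyphenyl)-N-methoxy-N-methylacetamide | COc1cc(OC)c(CC(=O)N(C)OC)c(OC)c1O | intermediate
8 | 2-[3-(benzyloxy)-2,4,6-trimethoxyphenyl]-N-methoxy-N-methylacetamide | COc1cc(OC)c(CC(=O)N(C)OC)c(OC)c1OCc1ccccc1 | intermediate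
9 | methyl (2E)-3-methoxybut-2-enoate | COC(=O)/C=C(/OC)C | starting material
10 | lithium 1,3-dimethoxybuta-1,3-dien-1-olate | C=C(OC)C=C([O-])OC.[Li+] | intermediate
11 | lithium alkoxide of the tetrahedral adduct of 10 with 8 | COC(=O)/C=C(/OC)CC([O-])(Cc1c(OC)cc(OC)c(OCc2ccccc2)c1OC)N(C)OC.[Li+] | intermediate
12 | methyl (2E)-6-[3-(benzyloxy)-2,4,6-trimethoxyphenyl]-3-methoxy-5-oxohex-2-enoate | COC(=O)/C=C(/OC)CC(=O)Cc1c(OC)cc(OC)c(OCc2ccccc2)c1OC | intermediate
13 | 2-[3-(benzyloxy)-2,4,6-trimethoxyphenyl]-5-methoxycyclohex-4-ene-1,3-dione (racemic, transient) | COC1=CC(=O)C(c2c(OC)cc(OC)c(OCc3ccccc3)c2OC)C(=O)C1 | intermediate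
14 | 2-[3-(benzyloxy)-2,4,6-trimethoxyphenyl]-5-methoxybenzene-1,3-diol | COc1cc(O)c(-c2c(OC)cc(OC)c(OCc3ccccc3)c2OC)c(O)c1 | intermediate
15 | 3-(benzyloxy)-2,2',4,4',6,6'-hexamethoxybiphenyl | COc1cc(OC)c(-c2c(OC)cc(OC)c(OCc3ccccc3)c2OC)c(OC)c1 | intermediate
16 | 2,2',4,4',6,6'-hexamethoxybiphenyl-3-ol (HMB-OH) | COc1cc(OC)c(-c2c(OC)cc(OC)c(O)c2OC)c(OC)c1 | intermediate
17 | 2,6-difluoro-4-methoxybenzaldehyde | COc1cc(F)c(C=O)c(F)c1 | starting material
18 | 4-methoxy-2,6-bis(HMB-oxy)benzaldehyde | COc1cc(Oc2c(OC)cc(OC)c(-c3c(OC)cc(OC)cc3OC)c2OC)c(C=O)c(Oc2c(OC)cc(OC)c(-c3c(OC)cc(OC)cc3OC)c2OC)c1 | intermediate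
19 | 4-methoxy-2,6-bis(HMB-oxy)phenyl formate | COc1cc(Oc2c(OC)cc(OC)c(-c3c(OC)cc(OC)cc3OC)c2OC)c(OC=O)c(Oc2c(OC)cc(OC)c(-c3c(OC)cc(OC)cc3OC)c2OC)c1 | intermediate
20 | 4-methoxy-2,6-bis(HMB-oxy)phenol | COc1cc(Oc2c(OC)cc(OC)c(-c3c(OC)cc(OC)cc3OC)c2OC)c(O)c(Oc2c(OC)cc(OC)c(-c3c(OC)cc(OC)cc3OC)c2OC)c1 | intermediate
21 | 2-fluoro-4-methoxy-6-(HMB-oxy)benzaldehyde | COc1cc(F)c(C=O)c(Oc2c(OC)cc(OC)c(-c3c(OC)cc(OC)cc3OC)c2OC)c1 | intermediate
22 | 4-bromo-2,6-dimethoxyphenol | COc1cc(Br)cc(OC)c1O | starting material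
23 | 2-(4-bromo-2,6-dimethoxyphenoxy)-4-methoxy-6-(HMB-oxy)benzaldehyde | COc1cc(Oc2c(OC)cc(Br)cc2OC)c(C=O)c(Oc2c(OC)cc(OC)c(-c3c(OC)cc(OC)cc3OC)c2OC)c1 | intermediate
24 | 2-(4-bromo-2,6-dimethoxyphenoxy)-4-methoxy-6-(HMB-oxy)phenyl formate | COc1cc(Oc2c(OC)cc(Br)cc2OC)c(OC=O)c(Oc2c(OC)cc(OC)c(-c3c(OC)cc(OC)cc3OC)c2OC)c1 | intermediate
25 | 2-(4-bromo-2,6-dimethoxyphenoxy)-4-methoxy-6-(HMB-oxy)phenol | COc1cc(Oc2c(OC)cc(Br)cc2OC)c(O)c(Oc2c(OC)cc(OC)c(-c3c(OC)cc(OC)cc3OC)c2OC)c1 | intermediate
26 | (3,5-dimethoxyphenyl)boronic acid | COc1cc(OC)cc(B(O)O)c1 | starting material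
27 | 1-(4-bromo-2,6-dimethoxyphenoxy)-2-(3,5-dimethoxyphenoxy)-5-methoxy-3-(HMB-oxy)benzene | COc1cc(OC)cc(Oc2c(Oc3c(OC)cc(Br)cc3OC)cc(OC)cc2Oc2c(OC)cc(OC)c(-c3c(OC)cc(OC)cc3OC)c2OC)c1 | intermediate
28 | tetracosa-O-methyl ether of 29 (all 24 hydroxyl groups as OMe) | COc1cc(OC)cc(Oc2c(Oc3c(OC)cc(Oc4c(Oc5c(OC)cc(OC)c(-c6c(OC)cc(OC)cc6OC)c5OC)cc(OC)cc4Oc4c(OC)cc(OC)c(-c5c(OC)cc(OC)cc5OC)c4OC)cc3OC)cc(OC)cc2Oc2c(OC)cc(OC)c(-c3c(OC)cc(OC)cc3OC)c2OC)c1 | intermediate
29 | CNP0294555.0 | Oc1cc(O)cc(Oc2c(Oc3c(O)cc(Oc4c(Oc5c(O)cc(O)c(-c6c(O)cc(O)cc6O)c5O)cc(O)cc4Oc4c(O)cc(O)c(-c5c(O)cc(O)cc5O)c4O)cc3O)cc(O)cc2Oc2c(O)cc(O)c(-c3c(O)cc(O)cc3O)c2O)c1 | target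

Total step count: 16.
Longest linear sequence: 14 (steps 1–8, then 11–16). Steps 9 and 10 form the second branch.

Steps most likely to fail

**Step 6.**
- Risk: The benzylic position may be deprotonated too rarely, or be too shielded by its two ortho-methoxy groups, for C–C bond formation. Material would then idle on the O-acylation side, or be drained by loss of the enol-ether methyl group and by retro-Claisen cleavage.
- Fallback (biaryl cross-coupling in place of ring synthesis; sets out from 22, comes back at 15):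
  - 22 is benzylated (BnBr, K2CO3, DMF) to 2-(benzyloxy)-5-bromo-1,3-dimethoxybenzene F1.
  - The bromide is exchanged for methoxide (NaOMe, CuBr, DMF–MeOH, 110 °C) to give 2-(benzyloxy)-1,3,5-trimethoxybenzene F2.
  - NBS in MeCN at 0 °C brominates one of the two equivalent free positions to 2-(benzyloxy)-4-bromo-1,3,5-trimethoxybenzene F3.
  - Suzuki–Miyaura coupling with 2,4,6-trimethoxyphenylboronic acid (Pd(OAc)2, SPhos, K3PO4, toluene–H2O, 100 °C) gives 15.

**Step 15.**
- Risk: C–O bond formation at the shielded phenolate oxygen may be slow. Reductive loss of bromine from 27 and oxidation of the electron-rich phenolate would then compete.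
- Fallback (sets out from 20, comes back at 28): the shielded phenol reacts earlier, without metal, with a small activated electrophile, and ring B is then built onto the product.
  - SNAr of 20 with 4-fluoro-2,6-dimethoxybenzaldehyde (Cs2CO3, DMSO, 110 °C) should give 2,6-dimethoxy-4-[4-methoxy-2,6-bis(HMB-oxy)phenoxy]benzaldehyde F4.
  - Baeyer–Villiger oxidation (mCPBA) leads to the ring C aryl formate F5, and methanolysis to the ring C phenol F6.
  - F6 takes the place of 22 in the operations of steps 12 to 14. These are SNAr with 21 to the ring B aldehyde F7, oxidation to the ring B aryl formate F8, methanolysis to the ring B phenol F9, and Chan–Lam coupling with 26 to 28.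

**Step 16.**
- Risk: Cleavage of 24 methyl ethers may stay incomplete once partly cleaved boron phenolates precipitate. The free polyphenol may also be lost to air oxidation during isolation.
- Fallback (derivatise, purify, release; sets out from 28, comes back at 29):
  - After the BBr3 treatment the crude polyphenol is not purified but acetylated at once (Ac2O, pyridine, argon) to the tetracosaacetate F10.
  - F10 is stable, can be chromatographed on silica, and can be separated from congeners that still carry methyl groups. Those congeners are returned to BBr3.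
  - Mild deacetylation with hydrazine hydrate in degassed THF–MeOH at 0 °C to rt then releases 29 under reducing, nearly neutral conditions.

Further compounds
F1 | step 6 | 2-(benzyloxy)-5-bromo-1,3-dimethoxybenzene | COc1cc(Br)cc(OC)c1OCc1ccccc1
F2 | step 6 | 2-(benzyloxy)-1,3,5-trimethoxybenzene | COc1cc(OC)c(OCc2ccccc2)c(OC)c1
F3 | step 6 | 2-(benzyloxy)-4-bromo-1,3,5-trimethoxybenzene | COc1cc(OC)c(OCc2ccccc2)c(OC)c1Br
F4 | step 15 | 2,6-dimethoxy-4-[4-methoxy-2,6-bis(HMB-oxy)phenoxy]benzaldehyde | COc1cc(Oc2c(OC)cc(OC)c(-c3c(OC)cc(OC)cc3OC)c2OC)c(Oc2cc(OC)c(C=O)c(OC)c2)c(Oc2c(OC)cc(OC)c(-c3c(OC)cc(OC)cc3OC)c2OC)c1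
F5 | step 15 | ring C aryl formate: 2,6-dimethoxy-4-[4-methoxy-2,6-bis(HMB-oxy)phenoxy]phenyl formate | COc1cc(Oc2c(OC)cc(OC)c(-c3c(OC)cc(OC)cc3OC)c2OC)c(Oc2cc(OC)c(OC=O)c(OC)c2)c(Oc2c(OC)cc(OC)c(-c3c(OC)cc(OC)cc3OC)c2OC)c1
F6 | step 15 | ring C phenol: 2,6-dimethoxy-4-[4-methoxy-2,6-bis(HMB-oxy)phenoxy]phenol | COc1cc(Oc2c(OC)cc(OC)c(-c3c(OC)cc(OC)cc3OC)c2OC)c(Oc2cc(OC)c(O)c(OC)c2)c(Oc2c(OC)cc(OC)c(-c3c(OC)cc(OC)cc3OC)c2OC)c1
F7 | step 15 | ring B aldehyde: 2-{2,6-dimethoxy-4-[4-methoxy-2,6-bis(HMB-oxy)phenoxy]phenoxy}-4-methoxy-6-(HMB-oxy)benzaldehyde | COc1cc(Oc2c(OC)cc(Oc3c(Oc4c(OC)cc(OC)c(-c5c(OC)cc(OC)cc5OC)c4OC)cc(OC)cc3Oc3c(OC)cc(OC)c(-c4c(OC)cc(OC)cc4OC)c3OC)cc2OC)c(C=O)c(Oc2c(OC)cc(OC)c(-c3c(OC)cc(OC)cc3OC)c2OC)c1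
F8 | step 15 | ring B aryl formate: formyloxy in place of the formyl group of F7 | COc1cc(Oc2c(OC)cc(Oc3c(Oc4c(OC)cc(OC)c(-c5c(OC)cc(OC)cc5OC)c4OC)cc(OC)cc3Oc3c(OC)cc(OC)c(-c4c(OC)cc(OC)cc4OC)c3OC)cc2OC)c(OC=O)c(Oc2c(OC)cc(OC)c(-c3c(OC)cc(OC)cc3OC)c2OC)c1
F9 | step 15 | ring B phenol: hydroxyl in place of the formyl group of F7 | COc1cc(Oc2c(OC)cc(Oc3c(Oc4c(OC)cc(OC)c(-c5c(OC)cc(OC)cc5OC)c4OC)cc(OC)cc3Oc3c(OC)cc(OC)c(-c4c(OC)cc(OC)cc4OC)c3OC)cc2OC)c(O)c(Oc2c(OC)cc(OC)c(-c3c(OC)cc(OC)cc3OC)c2OC)c1
F10 | step 16 | tetracosaacetate of 29 | CC(=O)Oc1cc(OC(C)=O)cc(Oc2c(Oc3c(OC(C)=O)cc(Oc4c(Oc5c(OC(C)=O)cc(OC(C)=O)c(-c6c(OC(C)=O)cc(OC(C)=O)cc6OC(C)=O)c5OC(C)=O)cc(OC(C)=O)cc4Oc4c(OC(C)=O)cc(OC(C)=O)c(-c5c(OC(C)=O)cc(OC(C)=O)cc5OC(C)=O)c4OC(C)=O)cc3OC(C)=O)cc(OC(C)=O)cc2Oc2c(OC(C)=O)cc(OC(C)=O)c(-c3c(OC(C)=O)cc(OC(C)=O)cc3OC(C)=O)c2OC(C)=O)c1
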